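## The problem

Compound 20 is an open chain with a ring system at each end. One end is a (5S)-3-methylideneoxolan-2-one whose C-gamma carries the chain CH2–C(CH3)(OH)–CH(OH)–CH2–O; the other end is umbelliferone, bound through O-7. No ring is fused to another, so the three stereocentres must be set without a permanent ring to help. The tertiary (S) and secondary (R) carbinols are adjacent and correspond to syn-dihydroxylation of a Z-trisubstituted alkene, a geometry an open chain does not hold reliably. C-gamma (S) stands 1,3 to the tertiary carbinol across a methylene, and neither acyclic centre controls the other well, so one must be set absolutely and relayed through a temporary ring. The exocyclic methylene lactone is a Michael acceptor that will not survive hydride, hydrogenation, phosphines or alkoxides. The coumarin is a second lactone and enoate that is opened by hydroxide, reduced by hydride and hydrogen, and attacked by electrophilic halogen. Both must therefore arrive late, after all strong reductions and C–C bond formation. The enabling feature is the five-carbon run from the aryloxymethyl carbon through both carbinol carbons and the chain CH2 to C-gamma, which has oxygen at both ends (the aryl ether oxygen and the lactone ring oxygen). Tying the lactone oxygen to the aryloxymethyl carbon at the aldehyde oxidation level gives a 2-alkoxyoxane, and removing the two hydroxyls gives a 4-methyl-3,6-dihydro-2H-pyran. That ring is the hetero-Diels–Alder adduct of a 1-alkoxy-3-methylbuta-1,3-diene and a glyoxylate, with the glyoxylate ester carbon as lactone C-beta; in it the alkene must be Z and the two groups flanking the ring oxygen are cis and shield one face.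

## Retrosynthesis

**20 from 19.** The two ketal C–O bonds of an acetonide on the tertiary/secondary diol are cut last. The diol must be masked because a free 1,2-diol next to the primary alcohol would compete in the etherification. The forward step needs only mild aqueous acid, which the methylene lactone, the aryl ether and the coumarin tolerate.

**19 from 17 and 18.** The exocyclic C=CH2 bond is cut to the α-phosphono lactone 17 and formaldehyde 18 (Horner–Wadsworth–Emmons). Carrying the methylene through earlier steps is not possible, because hydrogenolysis, borohydride and phosphine all lie upstream. The phosphonate is a robust latent methylene, and the forward step needs only a weak base.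

**17 from 15 and 16.** The aryl O–CH2 bond is cut to the primary alcohol 15 and umbelliferone 16 (Mitsunobu). Attaching the coumarin earlier would expose it to hydride and hydrogenolysis. A neutral Mitsunobu is preferred to a basic Williamson reaction because 15 has an acidic C–H. Compound 15 has only one free hydroxyl, so no selectivity is asked.

**15 from 12 (through 13 and 14).** The lactone acyl–O bond is cut, and in the retrosynthetic sense the C-gamma oxygen and the terminal carbon are tied back into a pyranoside. In 12 the ring oxygen protects the C-gamma hydroxyl and the anomeric carbon is a masked aldehyde. A benzyl acetal is chosen over the more usual methyl acetal for two reasons: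
- A methyl pyranoside flanked by an oxygenated carbon needs hot mineral acid, which would strip the acetonide first and release a free α,β-dihydroxy aldehyde prone to epimerisation and retro-aldol cleavage.
- The benzyl group leaves by hydrogenolysis at neutral pH.

The forward step asks that the lactol 13 be reduced faster than its α-centre epimerises, and that in 14 only the secondary hydroxyl lactonises. The primary hydroxyl would need a nine-membered ring.

**12 from 9 and 10 (through 11).** The C-beta–C-alpha bond is cut to the primary triflate 11 (from alcohol 9) and the carbanion of triethyl phosphonoacetate 10. Two neighbouring options were rejected: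
- Radical allylation of a derived iodide with a 2-(halomethyl)acrylate. Such acceptors take the radical at their CH2 terminus, which would insert one carbon too many and give the six-membered methylene lactone.
- An organozinc or organolithium at C-beta. It has the ring oxygen in the β-position and would fragment the pyran.

C-beta is therefore the electrophile, and the nucleophile brings C-alpha, the carbonyl carbon and the phosphonate needed later. The forward step asks for SN2 at a β-oxygenated primary carbon, hence the triflate.

**9 from 6 (through 8 and 7).** These are functional-group changes on an intact ring: ester to carbinol, diol to acetonide, and the two carbinol C–O bonds cut back to the ring alkene of 6. Dihydroxylating on the ring is preferred to any acyclic version because the ring fixes the Z geometry and places the benzyloxy and ester groups on one face, leaving the other open.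

**6 from 4 and 5.** The chain CH2–C-gamma bond and the O–acetal carbon bond are cut together (hetero-Diels–Alder). An aldol or allylation would make the same C–C bond but leave the 1,3-relationship to acyclic control. The precursors are the achiral diene 4 and ethyl glyoxylate 5. The forward reaction must be regioselective, must prefer cycloaddition to the ene pathway, must be endo (cis), and must be enantioselective.

**4 from 1 and 2 (through 3).** The diene's enol ether is traced to the dibenzyl acetal 3 by 1,4-elimination. Acetal 3 comes from 3-methylbut-2-enal 1 and benzyloxytrimethylsilane 2.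

## Roads not taken

**Alternative 1:** The same two carbinol C–O bonds are cut, but on the unsaturated six-membered lactone A1. Its C-6 is C-gamma, its chloromethyl carbon is C-beta and its carbonyl carbon is the future aryloxymethyl carbon. Osmium-catalysed dihydroxylation anti to the chloromethyl group would give A2.
- Merits: the ring enforces the Z geometry as in the chosen plan. C-gamma can be taken from a three-carbon chiral-pool chlorohydrin unit, so no asymmetric catalysis is needed. There is no acid-labile acetal.
- Weak points: the only control element is a homoallylic substituent lying pseudo-equatorially on a flattened ring, far from the alkene. The alkene is a trisubstituted enoate, a poor partner for an electrophilic osmium reagent. A2 is an α,β-dihydroxy lactone that epimerises and eliminates easily. Reducing its carbonyl later frees several hydroxyls at once, whereas in 8 the two chain ends remain distinct as ester and acetal.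
- Comparison: in steps to the stereotriad and in security of absolute configuration this road is at least as good as the chosen one. The chosen plan sets against it an allylic alkoxy group on the alkene-bearing ring, reinforced by a second cis substituent, giving a far stronger facial bias for the hardest relationship (C-gamma to the tertiary carbinol).

**Alternative 2:** The C-gamma–O bond is cut. The acyclic homoallylic tert-butyl carbonate A3, already carrying both carbinols and the coumarin ether, would be cyclised by an electrophilic iodine reagent to the iodomethyl cyclic carbonate A4, whose iodomethyl carbon is C-beta.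
- Merits: it is convergent, needs no temporary ring to be reopened, and uses a cyclisation that is dependable for secondary carbonates.
- Weak points: the carbonate must be placed on a tertiary alcohol, which is hard to acylate and ionises easily. The directing centre is quaternary, so selectivity depends on the small difference between methyl and a branched silyloxyalkyl group in the chair transition state. The electron-rich 7-alkoxycoumarin is exposed to electrophilic halogen. The iodide still needs the C-alpha unit, where direct radical allylation would again give the six-ring homologue. The carbonate must finally be removed with base in the presence of the coumarin.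
- Comparison: this road is better in convergence. The chosen plan sets against it that one catalytic event plus one ring-controlled addition fixes all three centres, and that the coumarin never meets halogen, hydride or base.

**Alternative 3:** The tertiary C–O bond is cut and would be made with inversion. In the epoxide A5, the tert-butyl carbonate on the C-gamma oxygen would open the trisubstituted epoxide at its tertiary carbon under a boron Lewis acid, giving the cyclic carbonate A6 with a free secondary hydroxyl.
- Merits: the α-methylene ester is already in place with the right carbon count. The endgame is short (carbonate cleavage and lactonisation). The 1,3-relationship is relayed intramolecularly.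
- Weak points: two independent reagent-controlled steps are needed. One is an enantioselective carbonyl allylation with a 2-(halomethyl)acrylate; the other is an asymmetric epoxidation of a trisubstituted alkene with no directing hydroxyl. Opening at a tertiary carbon has carbocation character, so inversion may erode or a 1,2-shift may intervene. The acrylate and coumarin must survive basic carbonate cleavage.
- Comparison: this road is shorter after its key step and needs no diol protection, and is better there. The chosen plan sets against it a single enantioselective step, relay through a rigid ring instead of an ionising epoxide, and late, neutral introduction of both sensitive groups.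

Key step: step 3

Assumption: the (R)-BINOL titanium catalyst is taken to direct the diene to the Re face of the glyoxylate, as it does the alkene in the glyoxylate-ene reaction, which gives (2R)-6; if the sense is the reverse, (S)-BINOL is used and nothing else changes.

## Route

Step 1
Reactants: 1 3-methylbut-2-enal; 2 benzyloxytrimethylsilane
Product: 3 3-methylbut-2-enal dibenzyl acetal [1,1-bis(benzyloxy)-3-methylbut-2-ene]
Conditions: 2 (2.2 equiv), TMSOTf (1 mol %), CH2Cl2, −78 °C; pyridine quench
Reagents that add atoms: none
Why: Silyl-triflate-catalysed acetalisation of an aldehyde with an alkoxysilane is driven by formation of the disiloxane and runs at −78 °C, so the enal should be acetalised without conjugate addition or double-bond migration.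

Step 2
Reactants: 3 3-methylbut-2-enal dibenzyl acetal
Product: 4 (E)-1-(benzyloxy)-3-methylbuta-1,3-diene
Conditions: TMSOTf (1.2 equiv), iPr2NEt (1.5 equiv), CH2Cl2, −20 °C → rt; filtration through basic alumina
Reagents that add atoms: none
Why: The silyl triflate ionises the acetal to the conjugated oxocarbenium ion and the hindered amine removes a proton from a γ-methyl group (1,4-elimination of an α,β-unsaturated acetal to a 1-alkoxydiene); the extended cation should give the E enol ether, the only geometry that can adopt the s-cis conformation needed in step 3.

Step 3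
Reactants: 4 (E)-1-(benzyloxy)-3-methylbuta-1,3-diene; 5 ethyl glyoxylate
Product: 6 ethyl (2R,6S)-6-(benzyloxy)-4-methyl-3,6-dihydro-2H-pyran-2-carboxylate (cis)
Conditions: (R)-BINOL/TiCl2(OiPr)2 (10 mol %), 4 Å MS, CH2Cl2, −30 °C; 5 freshly distilled
Reagents that add atoms: none
Why: The glyoxylate is activated by the BINOL-derived tetravalent titanium Lewis acid and reacts with the electron-rich diene in a normal-demand, asynchronous [4+2] cycloaddition; the closest known reaction type is the BINOL–titanium-catalysed hetero-Diels–Alder reaction of 1-alkoxydienes with glyoxylate esters. The unsubstituted diene terminus C-4, which carries the largest HOMO coefficient of the vinylogous enol ether, bonds to the aldehyde carbon (the chain CH2 to C-gamma bond), and the carbonyl oxygen bonds to the benzyloxy-bearing terminus C-1 (the O to acetal carbon bond), so the one ring closed is the six-membered 3,6-dihydro-2H-pyran, formed by intermolecular [4+2] cycloaddition. C-2 (R, the future C-gamma) is set by the catalyst, which leaves the Re face of the bound aldehyde open. C-6 (S) follows from the endo orientation of the ester toward the E enol ether, which places benzyloxy and ester cis. Regioselectivity is secured by the polarisation of the 1-alkoxydiene. Preference for cycloaddition over the glyoxylate-ene reaction at the 3-methyl group is secured by the alkoxy donor, which lets ring closure onto the developing oxocarbenium centre outrun proton transfer from the methyl group. The cis ratio is protected by the low temperature, which keeps the Lewis acid from ionising the allylic acetal of the product.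

Step 4
Reactants: 6 ethyl (2R,6S)-6-(benzyloxy)-4-methyl-3,6-dihydro-2H-pyran-2-carboxylate
Product: 7 ethyl (2R,4S,5S,6S)-6-(benzyloxy)-4,5-dihydroxy-4-methyloxane-2-carboxylate
Conditions: OsO4 (2 mol %), NMO (1.5 equiv), acetone/H2O, 0 °C → rt
Reagents that add atoms: N-methylmorpholine N-oxide C[N+]1([O-])CCOCC1 and water O (the two hydroxyl oxygens, delivered through OsO4 O=[Os](=O)(=O)=O)
Why: Catalytic syn-dihydroxylation of a ring alkene that can only be Z; OsO4 should add anti to the allylic benzyloxy group at C-6 (the usual sense for 2,3-unsaturated glycosides), which is also the face opposite the ester at C-2, so both carbinol centres are set relative to C-2 (the 5S descriptor reflects the acetal neighbour, not a different geometry from the target).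

Step 5
Reactants: 7 ethyl (2R,4S,5S,6S)-6-(benzyloxy)-4,5-dihydroxy-4-methyloxane-2-carboxylate
Product: 8 ethyl (3aS,4S,6R,7aS)-4-(benzyloxy)-2,2,7a-trimethyltetrahydro-4H-[1,3]dioxolo[4,5-c]pyran-6-carboxylate (the 4,5-acetonide of 7)
Conditions: Me2C(OMe)2, PPTS (cat.), acetone, rt
Reagents that add atoms: 2,2-dimethoxypropane COC(C)(C)OC
Why: Acid-catalysed ketal exchange onto a cis-1,2-diol on a six-membered ring closes a cis-fused dioxolane; the non-allylic benzyl pyranoside should be inert to PPTS at room temperature.

Step 6
Reactants: 8 ethyl (3aS,4S,6R,7aS)-4-(benzyloxy)-2,2,7a-trimethyltetrahydro-4H-[1,3]dioxolo[4,5-c]pyran-6-carboxylate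
Product: 9 [(3aS,4S,6R,7aS)-4-(benzyloxy)-2,2,7a-trimethyltetrahydro-4H-[1,3]dioxolo[4,5-c]pyran-6-yl]methanol
Conditions: LiAlH4, THF, 0 °C
Reagents that add atoms: none
Why: Hydride reduction of an ester to the primary alcohol; acetals and ketals are inert, and the strong reductant is used before any lactone, enoate or coumarin is present.

Step 7
Reactants: 9 [(3aS,4S,6R,7aS)-4-(benzyloxy)-2,2,7a-trimethyltetrahydro-4H-[1,3]dioxolo[4,5-c]pyran-6-yl]methanol; 10 triethyl phosphonoacetate
Product: 12 ethyl 3-[(3aS,4S,6R,7aS)-4-(benzyloxy)-2,2,7a-trimethyltetrahydro-4H-[1,3]dioxolo[4,5-c]pyran-6-yl]-2-(diethoxyphosphoryl)propanoate (both epimers at the phosphonate carbon), via primary triflate 11 (not isolated)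
Conditions: Tf2O, 2,6-lutidine, CH2Cl2, −78 °C; then cannulated into NaCH[P(O)(OEt)2]CO2Et (3 equiv, from 10 and NaH), THF/DMF, −40 °C → rt
Reagents that add atoms: trifluoromethanesulfonic anhydride O=S(=O)(OS(=O)(=O)C(F)(F)F)C(F)(F)F (supplies the triflyl group of 11 only; nothing of it remains in 12)
Why: SN2 alkylation of a phosphonate-stabilised carbanion by a primary triflate, the leaving group that makes displacement at a β-oxygenated carbon practical; the weakly basic anion should not eliminate, C-2 of the pyran is untouched, and the new centre is lost in step 10. Closure of the anomeric oxygen onto the triflate would need the benzyloxy, methyl and CH2OTf groups all axial, which this ring avoids.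

Step 8
Reactants: 12 ethyl 3-[(3aS,4S,6R,7aS)-4-(benzyloxy)-2,2,7a-trimethyltetrahydro-4H-[1,3]dioxolo[4,5-c]pyran-6-yl]-2-(diethoxyphosphoryl)propanoate
Product: 15 diethyl [(5R)-5-{[(4S,5R)-5-(hydroxymethyl)-2,2,4-trimethyl-1,3-dioxolan-4-yl]methyl}-2-oxooxolan-3-yl]phosphonate (both epimers at C-3), via lactol 13 (not isolated), via open-chain hydroxy ester 14 (not isolated)
Conditions: H2 (1 atm), Pd(OH)2/C, EtOH, rt; filter; NaBH4, 0 °C; AcOH quench; then DBU (cat.), PhMe, 50 °C
Reagents that add atoms: none
Why: Hydrogenolysis of the anomeric benzyl ether at neutral pH frees the lactol without touching the acetonide, borohydride reduces its open aldehyde form to the primary alcohol, and the released C-gamma hydroxyl closes the five-membered lactone onto the ester by base-catalysed transesterification (the primary hydroxyl would need a nine-membered ring). No stereocentre is made or broken; the 5R descriptor reflects the phosphorus substituent.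

Step 9
Reactants: 15 diethyl [(5R)-5-{[(4S,5R)-5-(hydroxymethyl)-2,2,4-trimethyl-1,3-dioxolan-4-yl]methyl}-2-oxooxolan-3-yl]phosphonate; 16 umbelliferone (7-hydroxy-2H-chromen-2-one)
Product: 17 diethyl [(5R)-2-oxo-5-{[(4S,5R)-2,2,4-trimethyl-5-{[(2-oxo-2H-chromen-7-yl)oxy]methyl}-1,3-dioxolan-4-yl]methyl}oxolan-3-yl]phosphonate (both epimers at C-3)
Conditions: PPh3, DIAD, THF, 0 °C → rt
Reagents that add atoms: none
Why: Mitsunobu etherification of the only free (primary) alcohol with an acidic phenol under neutral conditions; the phosphonate C–H is a much slower pronucleophile than the phenol, and no stereocentre is involved.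

Step 10
Reactants: 17 diethyl [(5R)-2-oxo-5-{[(4S,5R)-2,2,4-trimethyl-5-{[(2-oxo-2H-chromen-7-yl)oxy]methyl}-1,3-dioxolan-4-yl]methyl}oxolan-3-yl]phosphonate; 18 formaldehyde
Product: 19 (5S)-3-methylidene-5-{[(4S,5R)-2,2,4-trimethyl-5-{[(2-oxo-2H-chromen-7-yl)oxy]methyl}-1,3-dioxolan-4-yl]methyl}oxolan-2-one
Conditions: K2CO3, 37% aq. 18, THF, 0 °C → rt
Reagents that add atoms: none
Why: Horner–Wadsworth–Emmons methylenation of an α-phosphono-γ-butyrolactone with formaldehyde, the standard late-stage entry to α-methylene lactones; both C-3 epimers converge, and cold carbonate is mild enough that the coumarin should persist (5S is now the target descriptor at C-gamma).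

Step 11
Reactants: 19 (5S)-3-methylidene-5-{[(4S,5R)-2,2,4-trimethyl-5-{[(2-oxo-2H-chromen-7-yl)oxy]methyl}-1,3-dioxolan-4-yl]methyl}oxolan-2-one
Product: 20 (5S)-5-{(2S,3R)-2,3-dihydroxy-2-methyl-4-[(2-oxo-2H-chromen-7-yl)oxy]butyl}-3-methylideneoxolan-2-one
Conditions: 80% aq. AcOH, 45 °C
Reagents that add atoms: none
Why: Acid hydrolysis of the isopropylidene ketal; the methylene lactone, aryl ether and coumarin are stable to aqueous acid, and the tertiary hydroxyl cannot translactonise because that would require a seven-membered ring.

## Compound list

1 | 3-methylbut-2-enal | CC(C)=CC=O | starting material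
2 | benzyloxytrimethylsilane | C[Si](C)(C)OCc1ccccc1 | starting material
3 | 3-methylbut-2-enal dibenzyl acetal | CC(C)=CC(OCc1ccccc1)OCc1ccccc1 | intermediate
4 | (E)-1-(benzyloxy)-3-methylbuta-1,3-diene | C=C(C)/C=C/OCc1ccccc1 | intermediate
5 | ethyl glyoxylate | O=CC(=O)OCC | starting material
6 | ethyl (2R,6S)-6-(benzyloxy)-4-methyl-3,6-dihydro-2H-pyran-2-carboxylate | CCOC(=O)[C@H]1CC(C)=C[C@@H](OCc2ccccc2)O1 | intermediate
7 | ethyl (2R,4S,5S,6S)-6-(benzyloxy)-4,5-dihydroxy-4-methyloxane-2-carboxylate | CCOC(=O)[C@H]1C[C@](C)(O)[C@H](O)[C@@H](OCc2ccccc2)O1 | intermediate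
8 | ethyl (3aS,4S,6R,7aS)-4-(benzyloxy)-2,2,7a-trimethyltetrahydro-4H-[1,3]dioxolo[4,5-c]pyran-6-carboxylate | CCOC(=O)[C@H]1C[C@]2(C)OC(C)(C)O[C@@H]2[C@@H](OCc3ccccc3)O1 | intermediate
9 | [(3aS,4S,6R,7aS)-4-(benzyloxy)-2,2,7a-trimethyltetrahydro-4H-[1,3]dioxolo[4,5-c]pyran-6-yl]methanol | OC[C@H]1C[C@]2(C)OC(C)(C)O[C@@H]2[C@@H](OCc3ccccc3)O1 | intermediate
10 | triethyl phosphonoacetate | CCOC(=O)CP(=O)(OCC)OCC | starting material
11 | [(3aS,4S,6R,7aS)-4-(benzyloxy)-2,2,7a-trimethyltetrahydro-4H-[1,3]dioxolo[4,5-c]pyran-6-yl]methyl trifluoromethanesulfonate | O=S(=O)(OC[C@H]1C[C@]2(C)OC(C)(C)O[C@@H]2[C@@H](OCc3ccccc3)O1)C(F)(F)F | intermediate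
12 | ethyl 3-[(3aS,4S,6R,7aS)-4-(benzyloxy)-2,2,7a-trimethyltetrahydro-4H-[1,3]dioxolo[4,5-c]pyran-6-yl]-2-(diethoxyphosphoryl)propanoate (both epimers at C-2 of the propanoate) | CCOC(=O)C(C[C@H]1C[C@]2(C)OC(C)(C)O[C@@H]2[C@@H](OCc3ccccc3)O1)P(=O)(OCC)OCC | intermediate
13 | ethyl 2-(diethoxyphosphoryl)-3-[(3aS,6R,7aS)-4-hydroxy-2,2,7a-trimethyltetrahydro-4H-[1,3]dioxolo[4,5-c]pyran-6-yl]propanoate (lactol, both anomers) | CCOC(=O)C(C[C@H]1C[C@]2(C)OC(C)(C)O[C@@H]2C(O)O1)P(=O)(OCC)OCC | intermediate
14 | ethyl (4R)-2-(diethoxyphosphoryl)-4-hydroxy-5-[(4S,5R)-5-(hydroxymethyl)-2,2,4-trimethyl-1,3-dioxolan-4-yl]pentanoate | CCOC(=O)C(C[C@H](O)C[C@]1(C)OC(C)(C)O[C@@H]1CO)P(=O)(OCC)OCC | intermediate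
15 | diethyl [(5R)-5-{[(4S,5R)-5-(hydroxymethyl)-2,2,4-trimethyl-1,3-dioxolan-4-yl]methyl}-2-oxooxolan-3-yl]phosphonate (both C-3 epimers) | O=C1O[C@H](C[C@]2(C)OC(C)(C)O[C@@H]2CO)CC1P(=O)(OCC)OCC | intermediate
16 | umbelliferone (7-hydroxy-2H-chromen-2-one) | Oc1ccc2ccc(=O)oc2c1 | starting material
17 | diethyl [(5R)-2-oxo-5-{[(4S,5R)-2,2,4-trimethyl-5-{[(2-oxo-2H-chromen-7-yl)oxy]methyl}-1,3-dioxolan-4-yl]methyl}oxolan-3-yl]phosphonate (both C-3 epimers) | O=C1O[C@H](C[C@]2(C)OC(C)(C)O[C@@H]2COc3ccc4ccc(=O)oc4c3)CC1P(=O)(OCC)OCC | intermediate
18 | formaldehyde | C=O | starting material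
19 | (5S)-3-methylidene-5-{[(4S,5R)-2,2,4-trimethyl-5-{[(2-oxo-2H-chromen-7-yl)oxy]methyl}-1,3-dioxolan-4-yl]methyl}oxolan-2-one | C=C1C[C@@H](C[C@]2(C)OC(C)(C)O[C@@H]2COc3ccc4ccc(=O)oc4c3)OC1=O | intermediate
20 | (5S)-5-{(2S,3R)-2,3-dihydroxy-2-methyl-4-[(2-oxo-2H-chromen-7-yl)oxy]butyl}-3-methylideneoxolan-2-one | C=C1C[C@@H](C[C@](C)(O)[C@H](O)COc2ccc3ccc(=O)oc3c2)OC1=O | target

## Step count and weak points

Total: 11 steps. Longest linear sequence: 11 steps (1 to 20); compounds 2, 5, 10, 16 and 18 are purchased.

**Step 3 (key step).** The most likely failures are these: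
- Loss of periselectivity: after the first C–C bond forms, a proton may be transferred from the 3-methyl group instead of the ring closing.
- Lewis-acid ionisation of the allylic acetal, which would erode the cis relationship.
- Only moderate enantioselectivity with a benzyloxy diene in place of the usual methoxy diene.

Fallback: from 4, the cycloaddition is run with purchased (tert-butyldimethylsilyloxy)acetaldehyde under the chromium chloride Schiff-base complex CrCl(L), a milder trivalent chromium Lewis acid. L is the dianion of the imine from cis-1-aminoindan-2-ol and 3-(1-adamantyl)-2-hydroxy-5-methylbenzaldehyde, used as the enantiomer that gives the 2R adduct. This should give the cis dihydropyran silyl ether F1. OsO4/NMO then gives the diol F2, 2,2-dimethoxypropane/PPTS gives the acetonide silyl ether F3, and Bu4NF returns alcohol 9. Step 6 is then no longer needed.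

**Step 7.** Substitution at a primary carbon that is both β-branched and β-oxygenated may be slower than loss of the triflate by ionisation or elimination, and the ambident anion may alkylate on oxygen. Fallback: from 9, oxidation with Dess–Martin periodinane gives the aldehyde F4. Knoevenagel condensation with 10 (TiCl4, N-methylmorpholine, THF, 0 °C) gives the alkylidene phosphonoacetate F5. Hydrogenation (H2, Pd(OH)2/C) saturates the alkene and removes the benzyl group in one operation, giving lactol 13, where the route is rejoined inside step 8.

**Step 9.** Activation of a primary carbinol flanked by a fully substituted dioxolane carbon may be slow, so that the reduced azodicarboxylate is alkylated in place of the phenol. Fallback: from 15, Tf2O/2,6-lutidine at −78 °C gives the primary triflate F6, which is displaced at 0 °C by the potassium salt of 16 (K2CO3, 18-crown-6, DMF) in a Williamson etherification, giving 17.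

**Step 10.** Aqueous carbonate may open the coumarin lactone or add to the newly formed methylene lactone before the olefination is complete. Fallback: the order is reversed. From 15, the same methylenation with 18 gives the methylene lactone alcohol F7, and the Mitsunobu reaction with 16 is then run on F7 to give 19 directly, so the coumarin never meets base.

## Further compounds

F1 | step 3 | tert-butyl{[(2R,6S)-6-(benzyloxy)-4-methyl-3,6-dihydro-2H-pyran-2-yl]methoxy}dimethylsilane | CC(C)(C)[Si](C)(C)OC[C@H]1CC(C)=C[C@@H](OCc2ccccc2)O1
F2 | step 3 | (2R,4S,5S,6S)-6-(benzyloxy)-2-{[(tert-butyldimethylsilyl)oxy]methyl}-4-methyloxane-4,5-diol | CC(C)(C)[Si](C)(C)OC[C@H]1C[C@](C)(O)[C@H](O)[C@@H](OCc2ccccc2)O1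
F3 | step 3 | tert-butyl{[(3aS,4S,6R,7aS)-4-(benzyloxy)-2,2,7a-trimethyltetrahydro-4H-[1,3]dioxolo[4,5-c]pyran-6-yl]methoxy}dimethylsilane | CC(C)(C)[Si](C)(C)OC[C@H]1C[C@]2(C)OC(C)(C)O[C@@H]2[C@@H](OCc3ccccc3)O1
F4 | step 7 | (3aS,4S,6R,7aS)-4-(benzyloxy)-2,2,7a-trimethyltetrahydro-4H-[1,3]dioxolo[4,5-c]pyran-6-carbaldehyde | O=C[C@H]1C[C@]2(C)OC(C)(C)O[C@@H]2[C@@H](OCc3ccccc3)O1
F5 | step 7 | ethyl 3-[(3aS,4S,6R,7aS)-4-(benzyloxy)-2,2,7a-trimethyltetrahydro-4H-[1,3]dioxolo[4,5-c]pyran-6-yl]-2-(diethoxyphosphoryl)prop-2-enoate (alkene geometry not fixed) | CCOC(=O)C(=C[C@H]1C[C@]2(C)OC(C)(C)O[C@@H]2[C@@H](OCc3ccccc3)O1)P(=O)(OCC)OCC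
F6 | step 9 | {(4R,5S)-5-{[(2R)-4-(diethoxyphosphoryl)-5-oxooxolan-2-yl]methyl}-2,2,5-trimethyl-1,3-dioxolan-4-yl}methyl trifluoromethanesulfonate (the primary triflate of 15) | O=C1O[C@H](C[C@]2(C)OC(C)(C)O[C@@H]2COS(=O)(=O)C(F)(F)F)CC1P(=O)(OCC)OCC
F7 | step 10 | (5S)-5-{[(4S,5R)-5-(hydroxymethyl)-2,2,4-trimethyl-1,3-dioxolan-4-yl]methyl}-3-methylideneoxolan-2-one | C=C1C[C@@H](C[C@]2(C)OC(C)(C)O[C@@H]2CO)OC1=O
A1 | alternative 1 | (6R)-6-(chloromethyl)-4-methyl-5,6-dihydro-2H-pyran-2-one | CC1=CC(=O)O[C@@H](CCl)C1
A2 | alternative 1 | (3S,4S,6R)-6-(chloromethyl)-3,4-dihydroxy-4-methyloxan-2-one | C[C@@]1(O)[C@H](O)C(=O)O[C@@H](CCl)C1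
A3 | alternative 2 | tert-butyl (2R,3S)-2-[(tert-butyldimethylsilyl)oxy]-3-methyl-1-[(2-oxo-2H-chromen-7-yl)oxy]hex-5-en-3-yl carbonate | C=CC[C@](C)(OC(=O)OC(C)(C)C)[C@H](O[Si](C)(C)C(C)(C)C)COc1ccc2ccc(=O)oc2c1
A4 | alternative 2 | 7-{(2R)-2-[(tert-butyldimethylsilyl)oxy]-2-[(4S,6R)-6-(iodomethyl)-4-methyl-2-oxo-1,3-dioxan-4-yl]ethoxy}-2H-chromen-2-one | IC[C@H]1C[C@](C)(OC(=O)O1)[C@H](O[Si](C)(C)C(C)(C)C)COc1ccc2ccc(=O)oc2c1
A5 | alternative 3 | ethyl 2-{(2S)-2-[(tert-butoxycarbonyl)oxy]-3-[(2R,3R)-2-methyl-3-{[(2-oxo-2H-chromen-7-yl)oxy]methyl}oxiran-2-yl]propyl}prop-2-enoate | C=C(C[C@H](OC(=O)OC(C)(C)C)C[C@@]1(C)O[C@@H]1COc2ccc3ccc(=O)oc3c2)C(=O)OCC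
A6 | alternative 3 | ethyl 2-{[(4S,6S)-6-{(1R)-1-hydroxy-2-[(2-oxo-2H-chromen-7-yl)oxy]ethyl}-6-methyl-2-oxo-1,3-dioxan-4-yl]methyl}prop-2-enoate | C=C(C[C@H]1C[C@](C)(OC(=O)O1)[C@H](O)COc1ccc2ccc(=O)oc2c1)C(=O)OCC
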